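**Strategy.** The ether oxygen bridges C10 (quaternary, methyl-bearing) and C5 (the ether CH) of the ten-membered carbocycle (germacrane numbering), so the core is an 11-oxabicyclo[4.4.1]undecane: a decalin with an oxygen atom inserted into its ring-fusion bond. The route therefore builds a nor-eudesmane decalin carrying a tertiary hydroperoxide at C10. A Criegee rearrangement then shifts C5 from C10 to oxygen, forming the O–C5 bond with retention and creating both oxepane rings and the ten-membered carbocycle in one operation, and AlMe3 traps the bridged oxocarbenium ion at C10. The α-methylene lactone is closed last by carbonylation of an alkynol.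

Key step: step 10

Remark on numbering: germacrane locants are used for every intermediate. C10 is the ring-fusion carbon that becomes the methyl-bearing ether carbon, C5 the other ring-fusion (later ether CH) carbon, C4 the CH(CH3) carbon, C7 and C8 the lactone ring-fusion carbons, C9 the ester carbon. Ring A is C1–C5 plus C10; ring B is C5–C10.

Assumption: the (S,R,R) phosphoramidite is taken to give the 3S sense with Me2Zn as it does with Et2Zn; if not, its mirror image is used.

Step 1
Reactants: 1 cyclohex-2-en-1-one; 2 dimethylzinc; 3 allyl acetate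
Product: 5 (2R,3S)-3-methyl-2-(prop-2-en-1-yl)cyclohexan-1-one, via methylzinc enolate 4 (not isolated)
Conditions: Cu(OTf)2 (2 mol%), (S,R,R)-BINOL/bis(1-phenylethyl)amine phosphoramidite (4 mol%), Me2Zn, toluene, −30 °C; then Pd(PPh3)4 (4 mol%), allyl acetate, 0 °C
Reagents that add atoms: dimethylzinc (2), C[Zn]C; allyl acetate (3), C=CCOC(C)=O
Why: Copper-catalysed asymmetric conjugate addition sets C4, and the zinc enolate 4 undergoes Tsuji–Trost allylation at zerovalent palladium anti to the new methyl group, giving the 2,3-trans ketone (C5 is epimerisable, so trans is also the thermodynamic isomer).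

Step 2
Reactants: 5 (2R,3S)-3-methyl-2-(prop-2-en-1-yl)cyclohexan-1-one
Product: 6 (5S,6R)-5-methyl-6-(prop-2-en-1-yl)cyclohex-1-en-1-yl trifluoromethanesulfonate
Conditions: LDA, THF, −78 °C; then PhNTf2, −78 → 0 °C
Reagents that add atoms: N-phenylbis(trifluoromethanesulfonimide), O=S(=O)(N(c1ccccc1)S(=O)(=O)C(F)(F)F)C(F)(F)F
Why: Kinetic deprotonation occurs at the unhindered C1 methylene rather than the tertiary C5–H, and O-sulfonylation of the enolate (enol triflate formation) fixes the C10=C1 double bond without touching the stereocentres.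

Step 3
Reactants: 6 enol triflate; 7 carbon monoxide; 8 tributyl(vinyl)stannane
Product: 9 1-[(5S,6R)-5-methyl-6-(prop-2-en-1-yl)cyclohex-1-en-1-yl]prop-2-en-1-one
Conditions: Pd(PPh3)4 (3 mol%), LiCl (3 equiv), CO (1–3 atm), THF, 55 °C
Reagents that add atoms: carbon monoxide (7), [C-]#[O+]; tributyl(vinyl)stannane (8), C=C[Sn](CCCC)(CCCC)CCCC
Why: Carbonylative Stille coupling (oxidative addition of the vinyl triflate to zerovalent palladium, CO insertion, transmetalation) should give the cross-conjugated divinyl ketone and so attach C9 and C8.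

Step 4
Reactants: 9 divinyl ketone
Product: 10 (4aR,5S)-5-methyl-4a,5,6,7-tetrahydronaphthalen-1(4H)-one
Conditions: second-generation Grubbs catalyst (3 mol%), 1,4-benzoquinone (10 mol%), CH2Cl2 (5 mM), 40 °C
Reagents that add atoms: none
Why: Ring-closing metathesis between the allyl group and the acryloyl terminus closes ring B as a cyclohexenone with loss of ethene; the trisubstituted conjugated C10=C1 bond is inert, and benzoquinone suppresses ruthenium hydride isomerisation that could aromatise this tetrahydronaphthol tautomer (10 is used promptly).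

Step 5
Reactants: 10 dienone; 11 ethynyl(trimethyl)silane
Product: 12 tert-butyl(dimethyl)({(3S,4aR,5S)-5-methyl-3-[(trimethylsilyl)ethynyl]-3,4,4a,5,6,7-hexahydronaphthalen-1-yl}oxy)silane
Conditions: 11, n-BuLi, THF, −78 °C; ZnBr2, 0 °C; then 10, TBSOTf, Et2O/THF, −40 °C
Reagents that add atoms: ethynyl(trimethyl)silane (11), C#C[Si](C)(C)C; tert-butyldimethylsilyl trifluoromethanesulfonate, CC(C)(C)[Si](C)(C)OS(=O)(=O)C(F)(F)F
Why: Silyl-triflate-promoted conjugate addition of the alkynylzinc reagent should occur at C7, the β-carbon of the less substituted enone, by axial attack trans to the equatorial C5–C4 bond (the 3,5-trans rule of 5-substituted cyclohexenones), setting C7 and delivering the silyl dienol ether directly.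

Step 6
Reactants: 12 silyl dienol ether
Product: 13 (2R,3R,4aR,5S)-2-{[tert-butyl(dimethyl)silyl]oxy}-5-methyl-3-[(trimethylsilyl)ethynyl]-3,4,4a,5,6,7-hexahydronaphthalen-1(2H)-one
Conditions: mCPBA (1.0 equiv), NaHCO3, CH2Cl2, −20 → 0 °C
Reagents that add atoms: 3-chloroperoxybenzoic acid, O=C(OO)c1cccc(Cl)c1
Why: Rubottom oxidation: the electron-rich C8=C9 enol ether is epoxidised anti to the axial C7 alkynyl group and 1,4-silyl migration gives the α-silyloxy ketone with the C8 oxygen trans-diaxial to the C7 substituent.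

Step 7
Reactants: 13 α-silyloxy enone
Product: 14 (1S,2R,3R,4aR,5S)-2-{[tert-butyl(dimethyl)silyl]oxy}-5-methyl-3-[(trimethylsilyl)ethynyl]-1,2,3,4,4a,5,6,7-octahydronaphthalen-1-ol
Conditions: NaBH4, CeCl3·7H2O, MeOH, −78 °C
Reagents that add atoms: none
Why: Luche 1,2-reduction: hydride should attack C9 axially, anti to the axial C8–O bond (Felkin–Anh polar control), giving the equatorial alcohol cis to the silyl ether without conjugate reduction.

Step 8
Reactants: 14 allylic alcohol; 15 3-methylbutanoic acid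
Product: 16 (1R,2R,3R,4aR,5S)-2-{[tert-butyl(dimethyl)silyl]oxy}-5-methyl-3-[(trimethylsilyl)ethynyl]-1,2,3,4,4a,5,6,7-octahydronaphthalen-1-yl 3-methylbutanoate
Conditions: 3-methylbutanoic acid, PPh3, DIAD, toluene, 0 → 40 °C
Reagents that add atoms: 3-methylbutanoic acid (15), CC(C)CC(=O)O
Why: Mitsunobu esterification inverts C9 (SN2 displacement of the alkoxyphosphonium ion by the carboxylate), giving the 8,9-trans ester the target requires; if step 7 were to give the other epimer, plain acylation would serve instead.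

Step 9
Reactants: 16 allylic ester
Product: 18 (1S,2R,3R,4aR,5S,8aRS)-2-{[tert-butyl(dimethyl)silyl]oxy}-8a-hydroperoxy-5-methyl-3-[(trimethylsilyl)ethynyl]decahydronaphthalen-1-yl 3-methylbutanoate, via triethylsilyl peroxide 17 (not isolated)
Conditions: Co(acac)2 (10 mol%), O2 (1 atm), Et3SiH, ClCH2CH2Cl, rt; then PPTS, MeOH, 0 °C
Reagents that add atoms: dioxygen, O=O; triethylsilane, CC[SiH](CC)CC (silyl group carried only in 17)
Why: Mukaiyama–Isayama hydroperoxysilylation: hydrogen-atom transfer from a cobalt hydride to C1 gives the tertiary C10 radical, which traps O2 (Markovnikov), and mild methanolysis frees the hydroperoxide; C10 forms as an epimer mixture, which is harmless because this centre is destroyed in step 10, and the silylalkyne is inert.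

Step 10
Reactants: 18 tertiary hydroperoxide; 19 trimethylaluminium
Product: 22 (1R,2S,3R,4R,6R,7S)-3-{[tert-butyl(dimethyl)silyl]oxy}-1,7-dimethyl-4-[(trimethylsilyl)ethynyl]-11-oxabicyclo[4.4.1]undecan-2-yl 3-methylbutanoate, via peroxy trifluoroacetate 20 (not isolated), via bridgehead ketal trifluoroacetate 21 (not isolated)
Conditions: (CF3CO)2O (1.2 equiv), 2,6-di-tert-butyl-4-methylpyridine, CH2Cl2, −40 → 0 °C; then AlMe3 (4 equiv), −78 → 0 °C
Reagents that add atoms: trimethylaluminium (19), C[Al](C)C; trifluoroacetic anhydride, O=C(OC(=O)C(F)(F)F)C(F)(F)F (acyl group carried only in 20 and 21)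
Why: Acylation gives the peroxy trifluoroacetate 20, whose O–O bond ionises with concerted 1,2-shift of C5 from C10 to the proximal peroxide oxygen (Criegee rearrangement, the reaction type by which 9-decalyl peresters give 1-acyloxy-11-oxabicyclo[4.4.1]undecanes), so the O–C5 bond forms with retention at C5 while the C5–C10 ring-fusion bond is lost. Both oxepane rings (O–C5–C4–C3–C2–C1–C10 and O–C5–C6–C7–C8–C9–C10) and the ten-membered carbocycle arise by ring expansion through oxygen insertion, not by end-to-end cyclisation, so no ring-size constraint or high dilution applies. The bridged oxocarbenium ion collapses with trifluoroacetate to ketal ester 21, which AlMe3 re-ionises and methylates (Lewis-acid substitution of acyloxy ketals by organoaluminium reagents). C5 keeps its configuration because the shift is suprafacial, and the new quaternary C10 can carry its methyl group only exo to the one-atom oxygen bridge, so its configuration is dictated by C5 and both C10 epimers of 18 converge. The step needs migration of C5 rather than C1 or C9: C1 is primary, and C9 is deactivated by its own acyloxy group and the adjacent silyloxy group, whereas C5 is an unfunctionalised secondary alkyl carbon.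

Step 11
Reactants: 22 bridged ether
Product: 23 (1R,2S,3R,4R,6R,7S)-4-ethynyl-3-hydroxy-1,7-dimethyl-11-oxabicyclo[4.4.1]undecan-2-yl 3-methylbutanoate
Conditions: Bu4NF, AcOH, THF, 0 °C → rt
Reagents that add atoms: none
Why: Fluoride cleaves the C8 silyl ether and the alkynyl C–Si bond in one operation, the acetic acid buffer suppressing migration of the isovaleryl group to the freed C8 hydroxyl.

Step 12
Reactants: 23 alkynol; 7 carbon monoxide
Product: 24 (1R,2S,3R,7R,9R,10S)-1,10-dimethyl-6-methylidene-5-oxo-4,14-dioxatricyclo[7.4.1.0^{3,7}]tetradecan-2-yl 3-methylbutanoate (CNP0274454.1)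
Conditions: PdCl2 (5 mol%), PPh3 (10 mol%), SnCl2 (5 mol%), CO (7 atm), MeCN, 75 °C
Reagents that add atoms: carbon monoxide (7), [C-]#[O+]
Why: Palladium-catalysed cyclocarbonylation of a homopropargylic alcohol: an alkoxycarbonyl–palladium species formed from the C8 hydroxyl and CO adds across the alkyne (5-exo-dig) and protonolysis releases the trans-fused α-methylene-γ-butyrolactone without any enolate chemistry, leaving all stereocentres untouched.

**Compound list**

1 | cyclohex-2-en-1-one | O=C1C=CCCC1 | starting material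
2 | dimethylzinc | C[Zn]C | starting material
3 | allyl acetate | C=CCOC(C)=O | starting material
4 | methyl[(3S)-3-methylcyclohex-1-en-1-olato]zinc | C[Zn]OC1=C[C@@H](C)CCC1 | intermediate
5 | (2R,3S)-3-methyl-2-(prop-2-en-1-yl)cyclohexan-1-one | O=C1CCC[C@H](C)[C@H]1CC=C | intermediate
6 | (5S,6R)-5-methyl-6-(prop-2-en-1-yl)cyclohex-1-en-1-yl trifluoromethanesulfonate | O=S(=O)(OC1=CCC[C@H](C)[C@H]1CC=C)C(F)(F)F | intermediate
7 | carbon monoxide | [C-]#[O+] | starting material
8 | tributyl(vinyl)stannane | C=C[Sn](CCCC)(CCCC)CCCC | starting material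
9 | 1-[(5S,6R)-5-methyl-6-(prop-2-en-1-yl)cyclohex-1-en-1-yl]prop-2-en-1-one | C=CC(=O)C1=CCC[C@H](C)[C@H]1CC=C | intermediate
10 | (4aR,5S)-5-methyl-4a,5,6,7-tetrahydronaphthalen-1(4H)-one | O=C1C=CC[C@@H]2[C@@H](C)CCC=C12 | intermediate
11 | ethynyl(trimethyl)silane | C#C[Si](C)(C)C | starting material
12 | tert-butyl(dimethyl)({(3S,4aR,5S)-5-methyl-3-[(trimethylsilyl)ethynyl]-3,4,4a,5,6,7-hexahydronaphthalen-1-yl}oxy)silane | C[Si](C)(C)C#C[C@H]1C[C@@H]2[C@@H](C)CCC=C2C(O[Si](C)(C)C(C)(C)C)=C1 | intermediate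
13 | (2R,3R,4aR,5S)-2-{[tert-butyl(dimethyl)silyl]oxy}-5-methyl-3-[(trimethylsilyl)ethynyl]-3,4,4a,5,6,7-hexahydronaphthalen-1(2H)-one | C[Si](C)(C)C#C[C@H]1C[C@@H]2[C@@H](C)CCC=C2C(=O)[C@@H]1O[Si](C)(C)C(C)(C)C | intermediate
14 | (1S,2R,3R,4aR,5S)-2-{[tert-butyl(dimethyl)silyl]oxy}-5-methyl-3-[(trimethylsilyl)ethynyl]-1,2,3,4,4a,5,6,7-octahydronaphthalen-1-ol | C[Si](C)(C)C#C[C@H]1C[C@@H]2[C@@H](C)CCC=C2[C@H](O)[C@@H]1O[Si](C)(C)C(C)(C)C | intermediate
15 | 3-methylbutanoic acid | CC(C)CC(=O)O | starting material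
16 | (1R,2R,3R,4aR,5S)-2-{[tert-butyl(dimethyl)silyl]oxy}-5-methyl-3-[(trimethylsilyl)ethynyl]-1,2,3,4,4a,5,6,7-octahydronaphthalen-1-yl 3-methylbutanoate | C[Si](C)(C)C#C[C@H]1C[C@@H]2[C@@H](C)CCC=C2[C@@H](OC(=O)CC(C)C)[C@@H]1O[Si](C)(C)C(C)(C)C | intermediate
17 | (1S,2R,3R,4aR,5S,8aRS)-2-{[tert-butyl(dimethyl)silyl]oxy}-5-methyl-8a-[(triethylsilyl)peroxy]-3-[(trimethylsilyl)ethynyl]decahydronaphthalen-1-yl 3-methylbutanoate (C10 epimer mixture, centre left undefined) | C[Si](C)(C)C#C[C@H]1C[C@@H]2[C@@H](C)CCCC2(OO[Si](CC)(CC)CC)[C@@H](OC(=O)CC(C)C)[C@@H]1O[Si](C)(C)C(C)(C)C | intermediate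
18 | (1S,2R,3R,4aR,5S,8aRS)-2-{[tert-butyl(dimethyl)silyl]oxy}-8a-hydroperoxy-5-methyl-3-[(trimethylsilyl)ethynyl]decahydronaphthalen-1-yl 3-methylbutanoate (C10 epimer mixture, centre left undefined) | C[Si](C)(C)C#C[C@H]1C[C@@H]2[C@@H](C)CCCC2(OO)[C@@H](OC(=O)CC(C)C)[C@@H]1O[Si](C)(C)C(C)(C)C | intermediate
19 | trimethylaluminium | C[Al](C)C | starting material
20 | (1S,2R,3R,4aR,5S,8aRS)-2-{[tert-butyl(dimethyl)silyl]oxy}-5-methyl-8a-[(trifluoroacetyl)peroxy]-3-[(trimethylsilyl)ethynyl]decahydronaphthalen-1-yl 3-methylbutanoate | C[Si](C)(C)C#C[C@H]1C[C@@H]2[C@@H](C)CCCC2(OOC(=O)C(F)(F)F)[C@@H](OC(=O)CC(C)C)[C@@H]1O[Si](C)(C)C(C)(C)C | intermediate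
21 | (1S,2S,3R,4R,6R,7S)-3-{[tert-butyl(dimethyl)silyl]oxy}-7-methyl-2-[(3-methylbutanoyl)oxy]-4-[(trimethylsilyl)ethynyl]-11-oxabicyclo[4.4.1]undecan-1-yl trifluoroacetate | C[Si](C)(C)C#C[C@H]1C[C@H]2O[C@](OC(=O)C(F)(F)F)(CCC[C@@H]2C)[C@@H](OC(=O)CC(C)C)[C@@H]1O[Si](C)(C)C(C)(C)C | intermediate
22 | (1R,2S,3R,4R,6R,7S)-3-{[tert-butyl(dimethyl)silyl]oxy}-1,7-dimethyl-4-[(trimethylsilyl)ethynyl]-11-oxabicyclo[4.4.1]undecan-2-yl 3-methylbutanoate | C[Si](C)(C)C#C[C@H]1C[C@H]2O[C@](C)(CCC[C@@H]2C)[C@@H](OC(=O)CC(C)C)[C@@H]1O[Si](C)(C)C(C)(C)C | intermediate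
23 | (1R,2S,3R,4R,6R,7S)-4-ethynyl-3-hydroxy-1,7-dimethyl-11-oxabicyclo[4.4.1]undecan-2-yl 3-methylbutanoate | C#C[C@H]1C[C@H]2O[C@](C)(CCC[C@@H]2C)[C@@H](OC(=O)CC(C)C)[C@@H]1O | intermediate
24 | (1R,2S,3R,7R,9R,10S)-1,10-dimethyl-6-methylidene-5-oxo-4,14-dioxatricyclo[7.4.1.0^{3,7}]tetradecan-2-yl 3-methylbutanoate | C=C1C(=O)O[C@@H]2[C@@H]1C[C@H]1O[C@](C)(CCC[C@@H]1C)[C@H]2OC(=O)CC(C)C | target

**Step count and risks**

Total steps: 12. Longest linear sequence: 12 (from cyclohex-2-en-1-one).

Most likely to fail: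

Step 10. After the ring expansion, the bridgehead oxocarbenium ion may be intercepted by the carbonyl oxygen of the neighbouring C9 ester (dioxolanylium formation) or lose a proton instead of accepting methyl from aluminium; migration of the oxygenated C9 in place of C5 could also compete. Fallback: setting out from 18, the rearrangement is run with (CF3CO)2O and the hindered pyridine alone and quenched with aqueous NaHCO3, which hydrolyses ketal ester 21 to the bridgehead hemiketal F1 (ring-chain tautomer of the 5-hydroxy-10-ketone). Takai–Lombardo methylenation of its keto form (Zn, CH2Br2, TiCl4) should give the 10-methylidene 5-alcohol F2, and camphorsulfonic-acid-catalysed transannular Markovnikov hydroalkoxylation closes the O–C10 bond, rejoining the route at 22.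

Step 8. The alkoxyphosphonium intermediate may fail to form or to be displaced at the congested allylic carbinol beside the axial silyl ether, returning 14 or diverting to elimination or allylic transposition. Fallback: setting out from 14, activation and displacement are separated: ClCH2SO2Cl/pyridine should give the chloromethanesulfonate F3, which is displaced with inversion by CsO2CCH2CH(CH3)2 and 18-crown-6 in toluene at 80 °C, rejoining the route at 16.

Step 12. Formation of the alkoxycarbonyl–palladium species or its insertion into the alkyne may be outrun by alkyne oligomerisation or hydration under the Lewis-acidic, pressurised conditions. Fallback: setting out from 23, anti-Markovnikov hydroboration with dicyclohexylborane and oxidation with NaBO3·4H2O should give the aldehyde, which closes onto the C8 hydroxyl as the lactol F4. Fétizon oxidation (Ag2CO3 on Celite) gives the saturated lactone F5. LiHMDS then Eschenmoser's salt gives the Mannich base F6, and MeI followed by NaHCO3 eliminates trimethylamine, rejoining the route at 24. The lactone should enolise in preference to the less acidic, hindered isovalerate.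

Further compounds

F1 | step 10 | (1R,2S,3R,4R,6R,7S)-3-{[tert-butyl(dimethyl)silyl]oxy}-1-hydroxy-7-methyl-4-[(trimethylsilyl)ethynyl]-11-oxabicyclo[4.4.1]undecan-2-yl 3-methylbutanoate | C[Si](C)(C)C#C[C@H]1C[C@H]2O[C@](O)(CCC[C@@H]2C)[C@@H](OC(=O)CC(C)C)[C@@H]1O[Si](C)(C)C(C)(C)C
F2 | step 10 | (1R,2R,3R,5R,6S)-2-{[tert-butyl(dimethyl)silyl]oxy}-5-hydroxy-6-methyl-10-methylidene-3-[(trimethylsilyl)ethynyl]cyclodecyl 3-methylbutanoate | C[Si](C)(C)C#C[C@H]1C[C@@H](O)[C@@H](C)CCCC(=C)[C@@H](OC(=O)CC(C)C)[C@@H]1O[Si](C)(C)C(C)(C)C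
F3 | step 8 | (1S,2R,3R,4aR,5S)-2-{[tert-butyl(dimethyl)silyl]oxy}-5-methyl-3-[(trimethylsilyl)ethynyl]-1,2,3,4,4a,5,6,7-octahydronaphthalen-1-yl chloromethanesulfonate | C[Si](C)(C)C#C[C@H]1C[C@@H]2[C@@H](C)CCC=C2[C@H](OS(=O)(=O)CCl)[C@@H]1O[Si](C)(C)C(C)(C)C
F4 | step 12 | (1R,2S,3R,7R,9R,10S)-5-hydroxy-1,10-dimethyl-4,14-dioxatricyclo[7.4.1.0^{3,7}]tetradecan-2-yl 3-methylbutanoate (lactol, anomer mixture) | OC1C[C@H]2C[C@H]3O[C@](C)(CCC[C@@H]3C)[C@@H](OC(=O)CC(C)C)[C@@H]2O1
F5 | step 12 | (1R,2S,3R,7R,9R,10S)-1,10-dimethyl-5-oxo-4,14-dioxatricyclo[7.4.1.0^{3,7}]tetradecan-2-yl 3-methylbutanoate | O=C1C[C@H]2C[C@H]3O[C@](C)(CCC[C@@H]3C)[C@@H](OC(=O)CC(C)C)[C@@H]2O1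
F6 | step 12 | (1R,2S,3R,7R,9R,10S)-6-[(dimethylamino)methyl]-1,10-dimethyl-5-oxo-4,14-dioxatricyclo[7.4.1.0^{3,7}]tetradecan-2-yl 3-methylbutanoate (C6 epimer mixture) | O=C1C(CN(C)C)[C@H]2C[C@H]3O[C@](C)(CCC[C@@H]3C)[C@@H](OC(=O)CC(C)C)[C@@H]2O1
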